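**Plan**

1. Retrosynthesis, in this order: the two aryl O–Si bonds; then the C3–CH(OH) bond between the furanone and the 3,5-dibromo-4-methoxyphenyl carbinol; then the exocyclic C5=CH bond; then the C4–aryl bond.
2. Forward: the furanone ring is bought as 4-bromofuran-2(5H)-one. Its C4 aryl ring is attached by Suzuki–Miyaura coupling, the benzylidene at C5 by vinylogous aldol condensation, the aldehyde at C3 in the key step, and the silyl ethers are removed last.
3. Enabling feature: the O1–C2(=O)–C3=C4–C5=CH–aryl dienoate of the 5-benzylidenefuran-2(5H)-one ring. A Lewis base that adds to the exocyclic CH turns the ring into an aromatic 2-oxidofuran in which C5 is blocked and C3 is the free enolate carbon, so the C3–H bond is joined directly to the aldehyde carbon and the Lewis base leaves again.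
4. Stereochemistry: the single S carbinol centre is set in the key step by a chiral binaphthol-type Brønsted acid co-catalyst. The Z alkene is set under thermodynamic control in step 5 and re-formed in step 6.
5. All four bromine atoms and the methyl ether arrive with the building blocks, so no halogen or metal is ever placed at C3; the two phenols travel as triisopropylsilyl ethers.

Key step: step 6

Remark: by the CIP rules the carbinol centre of the target is S (OH > furanone C3 > aryl > H); compounds 1, 5, 7 and 12 are taken as catalogue chemicals.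

**Route**

Step 1
Reactants: 1 2-bromo-4-iodophenol
Product: 2 (2-bromo-4-iodophenoxy)triisopropylsilane
Conditions: TIPSCl, imidazole, DMF, rt
Reagents that add atoms: triisopropylsilyl chloride, CC(C)[Si](Cl)(C(C)C)C(C)C
Why: Imidazole-promoted O-silylation of the phenol removes the acidic proton before the Grignard step and places a bulky group next to the C–Br bond that shields it in the later palladium step.

Step 2
Reactants: 2 (2-bromo-4-iodophenoxy)triisopropylsilane
Product: 4 2-[3-bromo-4-(triisopropylsilyloxy)phenyl]-4,4,5,5-tetramethyl-1,3,2-dioxaborolane, via arylmagnesium chloride 3 (not isolated)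
Conditions: iPrMgCl·LiCl, THF, −20 to 0 °C; then iPrOBpin, −20 °C to rt; aq NH4Cl
Reagents that add atoms: 2-isopropoxy-4,4,5,5-tetramethyl-1,3,2-dioxaborolane, CC(C)OB1OC(C)(C)C(C)(C)O1
Why: Iodine–magnesium exchange with the turbo Grignard reagent is much faster at the C–I bond than at the C–Br bond, and the aryl Grignard reagent 3 is trapped at boron with loss of isopropoxide (halogen–metal exchange followed by borylation).

Step 3
Reactants: 4 2-[3-bromo-4-(triisopropylsilyloxy)phenyl]-4,4,5,5-tetramethyl-1,3,2-dioxaborolane; 5 4-bromofuran-2(5H)-one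
Product: 6 4-[3-bromo-4-(triisopropylsilyloxy)phenyl]furan-2(5H)-one
Conditions: PdCl2(PPh3)2 (5 mol %), K3PO4, THF/H2O, 45 °C
Reagents that add atoms: none
Why: Suzuki–Miyaura coupling in which zerovalent palladium inserts into the vinylogous acyl bromide of 5 far faster than into the electron-rich aryl C–Br bond shielded by the ortho silyloxy group.

Step 4
Reactants: 7 3-bromo-4-hydroxybenzaldehyde
Product: 8 3-bromo-4-(triisopropylsilyloxy)benzaldehyde
Conditions: TIPSCl, imidazole, DMF, rt
Reagents that add atoms: triisopropylsilyl chloride, CC(C)[Si](Cl)(C(C)C)C(C)C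
Why: Imidazole-promoted O-silylation masks the phenol, whose phenolate would otherwise deactivate the aldehyde and quench the silyl triflate of the next step.

Step 5
Reactants: 6 4-[3-bromo-4-(triisopropylsilyloxy)phenyl]furan-2(5H)-one; 8 3-bromo-4-(triisopropylsilyloxy)benzaldehyde
Product: 11 (5Z)-4-[3-bromo-4-(triisopropylsilyloxy)phenyl]-5-{[3-bromo-4-(triisopropylsilyloxy)phenyl]methylidene}furan-2(5H)-one, via silyloxyfuran 9 (not isolated), via aldol silyl ether 10 (not isolated)
Conditions: TBSOTf, iPr2NEt, CH2Cl2, 0 °C to rt; then DBU, rt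
Reagents that add atoms: none
Why: One-pot vinylogous Mukaiyama aldol condensation in which the silyloxyfuran 9 attacks the silyl-activated aldehyde through C5 and DBU then induces E1cB loss of silanolate from 10, giving the thermodynamically favoured Z alkene whose benzylidene aryl group points away from the C4 aryl ring.

Step 6
Reactants: 11 (5Z)-4-[3-bromo-4-(triisopropylsilyloxy)phenyl]-5-{[3-bromo-4-(triisopropylsilyloxy)phenyl]methylidene}furan-2(5H)-one; 12 3,5-dibromo-4-methoxybenzaldehyde
Product: 15 (5Z)-4-[3-bromo-4-(triisopropylsilyloxy)phenyl]-5-{[3-bromo-4-(triisopropylsilyloxy)phenyl]methylidene}-3-[(S)-(3,5-dibromo-4-methoxyphenyl)(hydroxy)methyl]furan-2(5H)-one, via phosphonium furanolate 13 (not isolated), via aldolate zwitterion 14 (not isolated)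
Conditions: 12 (2 equiv), PMe3 (0.3 equiv), (R)-3,3'-bis[3,5-bis(trifluoromethyl)phenyl]-5,5',6,6',7,7',8,8'-octahydro-1,1'-bi-2-naphthol (0.15 equiv), THF (1 M), −10 °C to rt
Reagents that add atoms: none
Why: Proposed new method: PMe3 adds reversibly to the exocyclic benzylidene carbon of the O1–C2(=O)–C3=C4–C5=CH dienoate of 11 (1,6-addition) because this converts the lactone ring into the aromatic 2-oxidofuran 13, whose C5 is blocked and whose free enolate carbon is C3; C3 adds to the carbonyl carbon of 12 to give 14, the now acidic C3–H is transferred to the alkoxide, and E1cB loss of PMe3 restores the C3=C4 and C5=CH bonds. The closest known reaction type is the trialkylphosphine-catalysed Morita–Baylis–Hillman reaction of cyclic enones with aldehydes under chiral binaphthol Brønsted acid co-catalysis, extended here by one vinyl unit so that the Lewis base enters at the delta carbon instead of the beta carbon, which in 11 is fully substituted. No ring is closed in this step. The new carbinol stereocentre is controlled by the chiral diol, which is hydrogen-bonded to the furanolate oxygen next to C3 and to the aldehyde oxygen in the C–C bond-forming transition state, and the diol enantiomer is selected so that C3 attacks the face of 12 that leads to the S alcohol (the (R)-diol is the first choice and its mirror image is used if the sense proves opposite). The step needs attack through C3 instead of C5 and no reaction at the four C–Br bonds: an adduct formed through C5 has no proton to lose and can only revert, so only the C3 adduct is drained to product, and the metal-free Lewis base does not touch aryl bromides, silyl ethers or the methyl ether. The Z geometry of the benzylidene is re-formed on loss of PMe3 because it keeps that aryl group away from the C4 aryl ring.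

Step 7
Reactants: 15 (5Z)-4-[3-bromo-4-(triisopropylsilyloxy)phenyl]-5-{[3-bromo-4-(triisopropylsilyloxy)phenyl]methylidene}-3-[(S)-(3,5-dibromo-4-methoxyphenyl)(hydroxy)methyl]furan-2(5H)-one
Product: 16 (5Z)-4-(3-bromo-4-hydroxyphenyl)-5-[(3-bromo-4-hydroxyphenyl)methylidene]-3-[(S)-(3,5-dibromo-4-methoxyphenyl)(hydroxy)methyl]furan-2(5H)-one
Conditions: HF·pyridine, pyridine, THF, 0 °C to rt
Reagents that add atoms: none
Why: Fluoride cleaves the two aryl O–Si bonds under weakly acidic buffered conditions, so that no phenolate forms that could trigger a vinylogous retro-aldol cleavage or racemisation of the carbinol, while the methyl ether, the enol lactone and the C–Br bonds are inert.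

**Compound list**

1 | 2-bromo-4-iodophenol | Oc1ccc(I)cc1Br | starting material
2 | (2-bromo-4-iodophenoxy)triisopropylsilane | CC(C)[Si](Oc1ccc(I)cc1Br)(C(C)C)C(C)C | intermediate
3 | [3-bromo-4-(triisopropylsilyloxy)phenyl]magnesium chloride (LiCl complex, formed in the flask) | CC(C)[Si](Oc1ccc([Mg]Cl)cc1Br)(C(C)C)C(C)C | intermediate
4 | 2-[3-bromo-4-(triisopropylsilyloxy)phenyl]-4,4,5,5-tetramethyl-1,3,2-dioxaborolane | CC(C)[Si](Oc1ccc(B2OC(C)(C)C(C)(C)O2)cc1Br)(C(C)C)C(C)C | intermediate
5 | 4-bromofuran-2(5H)-one | O=C1C=C(Br)CO1 | starting material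
6 | 4-[3-bromo-4-(triisopropylsilyloxy)phenyl]furan-2(5H)-one | O=C1C=C(c2ccc(O[Si](C(C)C)(C(C)C)C(C)C)c(Br)c2)CO1 | intermediate
7 | 3-bromo-4-hydroxybenzaldehyde | O=Cc1ccc(O)c(Br)c1 | starting material
8 | 3-bromo-4-(triisopropylsilyloxy)benzaldehyde | O=Cc1ccc(O[Si](C(C)C)(C(C)C)C(C)C)c(Br)c1 | intermediate
9 | tert-butyl({4-[3-bromo-4-(triisopropylsilyloxy)phenyl]furan-2-yl}oxy)dimethylsilane (formed in the flask) | CC(C)(C)[Si](C)(C)Oc1cc(-c2ccc(O[Si](C(C)C)(C(C)C)C(C)C)c(Br)c2)co1 | intermediate
10 | 4-[3-bromo-4-(triisopropylsilyloxy)phenyl]-5-{[3-bromo-4-(triisopropylsilyloxy)phenyl][(tert-butyldimethylsilyl)oxy]methyl}furan-2(5H)-one (formed in the flask, both diastereomers converge) | O=C1C=C(c2ccc(O[Si](C(C)C)(C(C)C)C(C)C)c(Br)c2)C(C(O[Si](C)(C)C(C)(C)C)c2ccc(O[Si](C(C)C)(C(C)C)C(C)C)c(Br)c2)O1 | intermediate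
11 | (5Z)-4-[3-bromo-4-(triisopropylsilyloxy)phenyl]-5-{[3-bromo-4-(triisopropylsilyloxy)phenyl]methylidene}furan-2(5H)-one | O=C1C=C(c2ccc(O[Si](C(C)C)(C(C)C)C(C)C)c(Br)c2)/C(=C/c2ccc(O[Si](C(C)C)(C(C)C)C(C)C)c(Br)c2)O1 | intermediate
12 | 3,5-dibromo-4-methoxybenzaldehyde | COc1c(Br)cc(C=O)cc1Br | starting material
13 | 4-[3-bromo-4-(triisopropylsilyloxy)phenyl]-5-{[3-bromo-4-(triisopropylsilyloxy)phenyl](trimethylphosphonio)methyl}furan-2-olate (zwitterion, formed in the flask, benzylic centre not controlled) | [O-]c1cc(-c2ccc(O[Si](C(C)C)(C(C)C)C(C)C)c(Br)c2)c(C(c2ccc(O[Si](C(C)C)(C(C)C)C(C)C)c(Br)c2)[P+](C)(C)C)o1 | intermediate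
14 | 4-[3-bromo-4-(triisopropylsilyloxy)phenyl]-5-{[3-bromo-4-(triisopropylsilyloxy)phenyl](trimethylphosphonio)methyl}-3-[(3,5-dibromo-4-methoxyphenyl)(oxido)methyl]furan-2(3H)-one (zwitterion, formed in the flask, carbinol centre arranged as in 15) | COc1c(Br)cc([C@H]([O-])C2C(=O)OC(C(c3ccc(O[Si](C(C)C)(C(C)C)C(C)C)c(Br)c3)[P+](C)(C)C)=C2c2ccc(O[Si](C(C)C)(C(C)C)C(C)C)c(Br)c2)cc1Br | intermediate
15 | (5Z)-4-[3-bromo-4-(triisopropylsilyloxy)phenyl]-5-{[3-bromo-4-(triisopropylsilyloxy)phenyl]methylidene}-3-[(S)-(3,5-dibromo-4-methoxyphenyl)(hydroxy)methyl]furan-2(5H)-one | COc1c(Br)cc([C@H](O)C2=C(c3ccc(O[Si](C(C)C)(C(C)C)C(C)C)c(Br)c3)/C(=C/c3ccc(O[Si](C(C)C)(C(C)C)C(C)C)c(Br)c3)OC2=O)cc1Br | intermediate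
16 | (5Z)-4-(3-bromo-4-hydroxyphenyl)-5-[(3-bromo-4-hydroxyphenyl)methylidene]-3-[(S)-(3,5-dibromo-4-methoxyphenyl)(hydroxy)methyl]furan-2(5H)-one | COc1c(Br)cc([C@H](O)C2=C(c3ccc(O)c(Br)c3)/C(=C/c3ccc(O)c(Br)c3)OC2=O)cc1Br | target

**Count and risks**

Total step count: 7. Longest linear sequence: 6 steps (steps 1, 2, 3, 5, 6 and 7).

First, step 6 (the proposed new method). The 1,6-addition of PMe3 to the hindered, donor-substituted benzylidene carbon may be too unfavourable for turnover. The phosphonium intermediate may be lost through ylide formation and Wittig-type olefination of 12. The diol may discriminate the two aldehyde faces poorly. The fallback uses known reaction types, sets out from 4 and comes back at 15. C4-selective Suzuki–Miyaura coupling of 4 with commercial 3,4-dibromofuran-2(5H)-one (PdCl2(MeCN)2, AsPh3, Ag2O, THF, 65 °C) should give 3-bromo-4-[3-bromo-4-(triisopropylsilyloxy)phenyl]furan-2(5H)-one F1. Vinylogous aldol condensation of F1 with 8 under the conditions of step 5 should give (5Z)-3-bromo-4-[3-bromo-4-(triisopropylsilyloxy)phenyl]-5-{[3-bromo-4-(triisopropylsilyloxy)phenyl]methylidene}furan-2(5H)-one F2. An asymmetric Nozaki–Hiyama–Kishi coupling of F2 with 12 (CrCl2, catalytic NiCl2, chiral sulfonamide ligand, Et3N, THF, rt) should then give 15. Zerovalent nickel is expected to insert into the electron-poor alkenyl C–Br bond next to the lactone carbonyl before it touches the electron-rich aryl C–Br bonds, and the ligand enantiomer is chosen to give the S alcohol.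

Second, step 3. The vinylogous acyl bromide 5 may be hydrolysed by the aqueous base, palladium may also insert into aryl C–Br bonds and cause oligomerisation, or the aryl silyl ether may be lost. The fallback builds the butenolide ring onto the arene instead of coupling onto a preformed ring; it sets out from 2 and comes back at 6. The Grignard reagent 3, made as in step 2, is acylated with 2-chloro-N-methoxy-N-methylacetamide (THF, −20 to 0 °C) to give 1-[3-bromo-4-(triisopropylsilyloxy)phenyl]-2-chloroethan-1-one F3. Displacement of chloride by diethylphosphonoacetic acid (Et3N, catalytic NaI, acetone, rt) gives 2-[3-bromo-4-(triisopropylsilyloxy)phenyl]-2-oxoethyl 2-(diethoxyphosphoryl)acetate F4. Intramolecular Horner–Wadsworth–Emmons olefination (LiCl, iPr2NEt, MeCN, rt) then closes the ring to 6.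

Third, step 5. Attack through C5 of the aryl-flanked silyloxyfuran may be slow, the elimination may stop at the aldol stage, or an aryl silyl ether may be lost to DBU. The fallback reverses the order of the two bond formations; it sets out from 5 and 8 and comes back at 11. Vinylogous aldol condensation of 5 with 8 (TBSOTf, iPr2NEt, CH2Cl2; then DBU) should give (5Z)-4-bromo-5-{[3-bromo-4-(triisopropylsilyloxy)phenyl]methylidene}furan-2(5H)-one F5, in which C5 is unhindered during the condensation. Suzuki–Miyaura coupling of F5 with 4 under the conditions of step 3 should then give 11.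

**Further compounds**

F1 | step 6 | 3-bromo-4-[3-bromo-4-(triisopropylsilyloxy)phenyl]furan-2(5H)-one | O=C1OCC(c2ccc(O[Si](C(C)C)(C(C)C)C(C)C)c(Br)c2)=C1Br
F2 | step 6 | (5Z)-3-bromo-4-[3-bromo-4-(triisopropylsilyloxy)phenyl]-5-{[3-bromo-4-(triisopropylsilyloxy)phenyl]methylidene}furan-2(5H)-one | O=C1C(Br)=C(c2ccc(O[Si](C(C)C)(C(C)C)C(C)C)c(Br)c2)/C(=C/c2ccc(O[Si](C(C)C)(C(C)C)C(C)C)c(Br)c2)O1
F3 | step 3 | 1-[3-bromo-4-(triisopropylsilyloxy)phenyl]-2-chloroethan-1-one | O=C(CCl)c1ccc(O[Si](C(C)C)(C(C)C)C(C)C)c(Br)c1
F4 | step 3 | 2-[3-bromo-4-(triisopropylsilyloxy)phenyl]-2-oxoethyl 2-(diethoxyphosphoryl)acetate | CCOP(=O)(CC(=O)OCC(=O)c1ccc(O[Si](C(C)C)(C(C)C)C(C)C)c(Br)c1)OCC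
F5 | step 5 | (5Z)-4-bromo-5-{[3-bromo-4-(triisopropylsilyloxy)phenyl]methylidene}furan-2(5H)-one | O=C1C=C(Br)/C(=C/c2ccc(O[Si](C(C)C)(C(C)C)C(C)C)c(Br)c2)O1
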